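Read the product as spent reagent, one for one, and count half-lives of reagent.

in all of them: free catalyst 3.5 mM; added ligand 10 mM; impurity 0.72 mM
- Friday's: left-handed substrate 0.048 M; right-handed substrate 0.048 M; reagent 0.0426 M; run made earlier
- Monday's: left-handed substrate 0.11 M; right-handed substrate 0.11 M; reagent 0.0426 M; run made earlier
- Tuesday's: left-handed substrate 0.071 M; right-handed substrate 0.071 M; reagent 0.085 M; run made earlier
- flask: left-handed substrate 0.071 M; right-handed substrate 0.071 M; reagent 0.0426 M; time 2.5 min

| run | time / s | left-handed product / % | right-handed product / % |
|---|---|---|---|
| Friday's | 30.0 | 8.5 | 3.6 |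
| Friday's | 60.0 | 12.8 | 5.5 |
| Friday's | 90.0 | 14.9 | 8.0 |
| Friday's | 120 | 16.3 | 9.8 |
| Monday's | 10.0 | 3.2 | 0.7 |
| Monday's | 20.0 | 5.8 | 2.0 |
| Monday's | 50.0 | 9.0 | 3.9 |
| Monday's | 120 | 10.4 | 6.9 |
| Tuesday's | 15.0 | 9.8 | 3.1 |
| Tuesday's | 40.0 | 17.2 | 7.4 |
| Tuesday's | 80.0 | 22.3 | 12.5 |
| Tuesday's | 120 | 23.8 | 16.7 |

(scatter of a reading: 0.3 percentage points)

- free catalyst is single-handed; left-handed substrate and right-handed substrate are mirror images of each other, charged as a racemate, each of them at the stated concentration
- an excess is the difference of the two amounts in percent of their sum
- an excess is below zero if the other one leads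

* excess of left-handed product over right-handed product in the product at 3.0 s
* excess of left-handed product over right-handed product in the product at 2.5 min
* part of the left-handed substrate and right-handed substrate charged together that has reacted at 2.5 min

By 120 s, Friday's readings give an average reagent half-life of 93.8 s. Monday's, with more substrate, give 37.2 s. Their ratio, 2.52, stands near the ratio of substrate charges, 2.29, so treat half-life times substrate charge as steady at this c(reagent) and this catalyst charge, a pseudo-first-order reckoning. For the flask this gives 60.5 s: the reagent half-life, the average time in which c(reagent) halves.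

Now climb the ladder for the flask. At 3.0 s in the flask only 0.0496 of a half-life has passed, so this average clock puts the reagent used at 3.38%, and the product there is the first batch made. Next comes the excess: in Monday's run it fell from 64.1% to 20.2%, a half-life of 66.1 s, read with the scatter of its readings. Last, the substrates: the flask's reagent, charged below the two together, is the limiting reagent, with a ceiling of 30.0% reacted. At 2.5 min the flask has had 2.48 half-lives, so my own estimate is 17.9% of its reagent left and 24.6% reacted.

The forecast gives an excess of 62% (52% to 73%) at 3.0 s, an excess of 15% (9% to 20%) at 2.5 min and 24% (22% to 26%) reacted at 2.5 min, reasoning that “the catalyst seems to convert”.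

The flask gives an excess of 57.9% at 3.0 s, an excess of 17.2% at 2.5 min and 24.2% reacted at 2.5 min, inside each range of the forecast, with 19% of its reagent left against the 17.9% counted on 60.5 s.

    reagent + free catalyst + right-handed substrate → free catalyst + right-handed product (k = 18.1 L² mol⁻² s⁻¹)
    free catalyst + added ligand ⇌ idle complex (K = 58.6 L mol⁻¹, k = 0.529 L mol⁻¹ s⁻¹)
    reagent + free catalyst + left-handed substrate → free catalyst + left-handed product (k = 70.9 L² mol⁻² s⁻¹)
    left-handed product ⇌ right-handed product (k = 0.00593 s⁻¹)
    free catalyst + impurity → spent catalyst (k = 720 L mol⁻¹ s⁻¹)

The swap between the products relaxes with a half-life of 0.974 min, both ways together, against 1.9 min for the flask's reagent at 2.5 min by making left-handed product alone, and at that moment left-handed product is still made 1.43 times faster than used up, each step taken net. A reacted part near the forecast's 24% does not hold in the neighbour flask charged with 0.0014 M of free catalyst: take the half-life as inversely proportional to catalyst charged less impurity, and 60.5 s stretches to 247 s, which gives 10.3% reacted. The computed neighbour flask gives 11.2%, below the forecast's range.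

The readings are simulated with constants of no real substance, noise included.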